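**Plan**

1. Numbering: ring C1 (CO2H), C2 and C4 (OH), C6 (side chain); chain C1' (benzylic) to C13'. The retrosynthesis first cuts the two acetate C–O bonds and the three O–benzyl protecting bonds, then the C1(=O)–O(C2') bond of a temporary δ-lactone, then C6–C1', and last C10'–C11' and the oxirane of the chain.
2. Enabling feature: the C1 carboxyl group has exactly one free ortho C–H (C6, because C2 carries oxygen). C6–C1'H2–C2'(O) is the pattern of a terminal epoxide opened at its CH2, and the C2' oxygen lies δ to the carboxyl carbon, so a six-membered lactone (isochroman-1-one) can close.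
3. Forward: the C13 chain is built first (C10 Grignard reagent plus a C3 epoxide, then acetate, epoxidation and resolution). It is joined to the intact benzene ring of 2,4-bis(benzyloxy)benzoic acid by carboxylate-directed C–H alkylation with lactonisation. The lactone, the only ring formed, is opened again and held open as a benzyl ester; diacetylation and hydrogenolysis follow.
4. Stereochemistry: C12' comes from (R)-propylene oxide. C2' comes from hydrolytic kinetic resolution of the terminal epoxide. Every later bond is made at a neighbouring CH2 or at oxygen, so neither centre is touched again.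

Key step: step 6

Remark: the SMILES is read as the (2R,12R)-2,12-bis(acetyloxy)tridecyl chain on C6 of 2,4-dihydroxybenzoic acid.

**Route**

Step 1
Reactants: 1 2,4-dihydroxybenzoic acid
Product: 3 2,4-bis(benzyloxy)benzoic acid, via benzyl 2,4-bis(benzyloxy)benzoate 2 (not isolated)
Conditions: BnBr (3.3 equiv), K2CO3, DMF, 60 °C; then KOH, MeOH/H2O, reflux; then aq. HCl to pH 2
Reagents that add atoms: benzyl bromide, BrCc1ccccc1; potassium hydroxide, [K+].[OH-]
Why: Williamson alkylation of both phenols and the carboxylate, then saponification of the ester alone (aryl benzyl ethers are inert to hydroxide), should free the carboxyl group that directs step 6 and leave benzyl ethers that can be removed at the end without harming acetates.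

Step 2
Reactants: 4 10-bromodec-1-ene; 5 (R)-2-methyloxirane
Product: 7 (2R)-tridec-12-en-2-ol, via dec-9-en-1-ylmagnesium bromide 6 (not isolated)
Conditions: Mg, THF, 40 °C; then 5, CuI (10 mol%), THF, −30 °C to 0 °C; aq. NH4Cl
Reagents that add atoms: none
Why: The CuI-catalysed Grignard opening of a terminal epoxide is an SN2 attack at the unsubstituted CH2, so the C–O stereocentre of 5 should pass unchanged into C2 of 7 (C12' of the target).

Step 3
Reactants: 7 (2R)-tridec-12-en-2-ol
Product: 8 (2R)-tridec-12-en-2-yl acetate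
Conditions: Ac2O, pyridine, DMAP (cat.), CH2Cl2, 0 °C to 20 °C
Reagents that add atoms: acetic anhydride, CC(=O)OC(C)=O
Why: DMAP-catalysed acylation gives an acetate that shields the secondary alcohol from oxidation by divalent palladium in step 6 and leaves without an extra step when the lactone is saponified in step 7.

Step 4
Reactants: 8 (2R)-tridec-12-en-2-yl acetate
Product: 9 (2R)-11-(oxiran-2-yl)undecan-2-yl acetate (both epimers at the oxirane carbon)
Conditions: mCPBA, CH2Cl2, 0 °C to 20 °C
Reagents that add atoms: 3-chloroperoxybenzoic acid, OOC(=O)c1cccc(Cl)c1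
Why: Prilezhaev epoxidation of the isolated terminal alkene should leave the ester untouched, and no facial control is needed because step 5 resolves the new centre.

Step 5
Reactants: 9 (2R)-11-(oxiran-2-yl)undecan-2-yl acetate (both epimers)
Product: 10 (2R)-11-[(2R)-oxiran-2-yl]undecan-2-yl acetate
Conditions: (R,R)-(salen)Co(OAc) (0.5 mol%; salen = N,N'-bis(3,5-di-tert-butylsalicylidene)-1,2-cyclohexanediaminate), H2O (0.55 equiv), THF, 0 °C to 20 °C
Reagents that add atoms: none
Why: In the Jacobsen hydrolytic kinetic resolution the (R,R)-configured cobalt salen catalyst should hydrate the epimer with the (S)-oxirane selectively through its cooperative two-metal mechanism, leaving the (R)-oxirane, which fixes C2' of the target.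

Step 6
Reactants: 3 2,4-bis(benzyloxy)benzoic acid (1.5 equiv); 10 (2R)-11-[(2R)-oxiran-2-yl]undecan-2-yl acetate
Product: 11 (2R)-11-[(3R)-6,8-bis(benzyloxy)-1-oxo-3,4-dihydro-1H-isochromen-3-yl]undecan-2-yl acetate
Conditions: Pd(OAc)2 (5 mol%), N-acetyl-L-tert-leucine (10 mol%), KOAc (1 equiv), (CF3)2CHOH, 75 °C
Reagents that add atoms: none
Why: The potassium carboxylate of 3 binds divalent palladium, the amino acid ligand assists concerted metalation–deprotonation of the only ortho C–H (C6) to a five-membered aryl-palladium carboxylate chelate, the aryl–palladium bond opens the hydrogen-bond-activated epoxide at its terminal CH2 in a redox-neutral SN2 step, and the resulting alkoxide acylates on the carboxyl group with loss of water, releasing divalent palladium. The closest known reaction type is the carboxylate-directed Pd(OAc)2-catalysed ortho-C–H alkylation of benzoic acids with terminal epoxides to give 3-substituted 3,4-dihydroisocoumarins. The one ring formed, the δ-lactone, closes by 6-exo-trig addition–elimination of the C2' oxygen on the C1 carboxyl carbon. No new stereocentre arises: C3 of the lactone is the untouched C–O carbon of the (R)-oxirane because attack occurs at the CH2, and the remote acetate-bearing centre is not involved. The step needs site selectivity on the arene (secured by the single ortho C–H, C2 being blocked by OBn), terminal regioselectivity on the epoxide (steric), and mono-alkylation (secured because lactonisation consumes the directing carboxylate). It also needs the absence of an oxidisable free alcohol, which the acetate secures.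

Step 7
Reactants: 11 (2R)-11-[(3R)-6,8-bis(benzyloxy)-1-oxo-3,4-dihydro-1H-isochromen-3-yl]undecan-2-yl acetate
Product: 13 benzyl 2,4-bis(benzyloxy)-6-[(2R,12R)-2,12-dihydroxytridecyl]benzoate, via potassium 2,4-bis(benzyloxy)-6-[(2R,12R)-2,12-dihydroxytridecyl]benzoate 12 (not isolated)
Conditions: KOH (2.5 equiv), THF/MeOH/H2O, 60 °C; solid CO2 to pH 8–9, evaporate; BnBr (1.2 equiv), DMF, 20 °C
Reagents that add atoms: potassium hydroxide, [K+].[OH-]; benzyl bromide, BrCc1ccccc1
Why: Saponification opens the lactone (and cleaves the C12' acetate), and SN2 O-alkylation of the carboxylate under bicarbonate buffering should fix the open form as an ester without passing through the free hydroxy acid that would relactonise, while the secondary alcohols stay unalkylated at this basicity.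

Step 8
Reactants: 13 benzyl 2,4-bis(benzyloxy)-6-[(2R,12R)-2,12-dihydroxytridecyl]benzoate
Product: 14 benzyl 2,4-bis(benzyloxy)-6-[(2R,12R)-2,12-bis(acetyloxy)tridecyl]benzoate
Conditions: Ac2O, Et3N, DMAP (cat.), CH2Cl2, 0 °C
Reagents that add atoms: acetic anhydride, CC(=O)OC(C)=O
Why: DMAP-catalysed acetylation of both secondary alcohols should outrun attack of the C2' hydroxyl on the hindered 2,6-disubstituted benzyl ester, and once acetylated the C2' oxygen can no longer lactonise.

Step 9
Reactants: 14 benzyl 2,4-bis(benzyloxy)-6-[(2R,12R)-2,12-bis(acetyloxy)tridecyl]benzoate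
Product: 15 2-[(2R,12R)-2,12-bis(acetyloxy)tridecyl]-4,6-dihydroxybenzoic acid (target)
Conditions: H2 (1 atm), 10% Pd/C, EtOAc, 20 °C
Reagents that add atoms: none
Why: Hydrogenolysis should cleave the three O–benzyl bonds (two ethers and the ester) under neutral conditions that leave the alkyl acetates and both stereocentres untouched.

**Compound list**

1 | 2,4-dihydroxybenzoic acid | OC(=O)c1ccc(O)cc1O | starting material
2 | benzyl 2,4-bis(benzyloxy)benzoate | O=C(OCc1ccccc1)c1ccc(OCc2ccccc2)cc1OCc1ccccc1 | intermediate (not isolated)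
3 | 2,4-bis(benzyloxy)benzoic acid | OC(=O)c1ccc(OCc2ccccc2)cc1OCc1ccccc1 | intermediate
4 | 10-bromodec-1-ene | BrCCCCCCCCC=C | starting material
5 | (R)-2-methyloxirane ((R)-propylene oxide) | C[C@@H]1CO1 | starting material
6 | dec-9-en-1-ylmagnesium bromide | Br[Mg]CCCCCCCCC=C | intermediate (not isolated)
7 | (2R)-tridec-12-en-2-ol | C[C@@H](O)CCCCCCCCCC=C | intermediate
8 | (2R)-tridec-12-en-2-yl acetate | C[C@@H](OC(C)=O)CCCCCCCCCC=C | intermediate
9 | (2R)-11-(oxiran-2-yl)undecan-2-yl acetate, both epimers at the oxirane carbon | C[C@@H](OC(C)=O)CCCCCCCCCC1CO1 | intermediate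
10 | (2R)-11-[(2R)-oxiran-2-yl]undecan-2-yl acetate | C[C@@H](OC(C)=O)CCCCCCCCC[C@@H]1CO1 | intermediate
11 | (2R)-11-[(3R)-6,8-bis(benzyloxy)-1-oxo-3,4-dihydro-1H-isochromen-3-yl]undecan-2-yl acetate | C[C@@H](OC(C)=O)CCCCCCCCC[C@@H]1Cc2cc(OCc3ccccc3)cc(OCc3ccccc3)c2C(=O)O1 | intermediate
12 | potassium 2,4-bis(benzyloxy)-6-[(2R,12R)-2,12-dihydroxytridecyl]benzoate | C[C@@H](O)CCCCCCCCC[C@@H](O)Cc1cc(OCc2ccccc2)cc(OCc2ccccc2)c1C(=O)[O-].[K+] | intermediate (not isolated)
13 | benzyl 2,4-bis(benzyloxy)-6-[(2R,12R)-2,12-dihydroxytridecyl]benzoate | C[C@@H](O)CCCCCCCCC[C@@H](O)Cc1cc(OCc2ccccc2)cc(OCc2ccccc2)c1C(=O)OCc1ccccc1 | intermediate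
14 | benzyl 2,4-bis(benzyloxy)-6-[(2R,12R)-2,12-bis(acetyloxy)tridecyl]benzoate | C[C@@H](OC(C)=O)CCCCCCCCC[C@@H](OC(C)=O)Cc1cc(OCc2ccccc2)cc(OCc2ccccc2)c1C(=O)OCc1ccccc1 | intermediate
15 | 2-[(2R,12R)-2,12-bis(acetyloxy)tridecyl]-4,6-dihydroxybenzoic acid | C[C@@H](OC(C)=O)CCCCCCCCC[C@@H](OC(C)=O)Cc1cc(O)cc(O)c1C(=O)O | target

**Step count and risks**

Total steps: 9. Longest linear sequence: 8 steps (steps 2 to 9, from 4 and 5 to 15); the arene branch is step 1 and joins at step 6.

Step 6 (highest risk). The aryl–palladium intermediate may open the unactivated long-chain epoxide too slowly, so that isomerisation or solvolysis of the epoxide, or protodecarboxylation of the electron-rich acid, uses up the partners before coupling. The fallback sets out from 10, forms the same aryl–CH2 bond by classical nucleophilic opening, and comes back to the route at 11. Commercial 5-bromoresorcinol is dibenzylated (BnBr, K2CO3, DMF) to 1,3-bis(benzyloxy)-5-bromobenzene F1. Mg in THF converts it into 3,5-bis(benzyloxy)phenylmagnesium bromide F2. Under CuI catalysis at −30 °C, where the acetate should not be attacked, F2 should open 10 at the terminal CH2 to give (2R,12R)-13-[3,5-bis(benzyloxy)phenyl]-12-hydroxytridecan-2-yl acetate F3. NBS in MeCN at 0 °C should brominate the ring ortho to the chain and para to a benzyloxy group, giving (2R,12R)-13-[3,5-bis(benzyloxy)-2-bromophenyl]-12-hydroxytridecan-2-yl acetate F4. Carbonylative lactonisation (Pd(OAc)2, Xantphos, CO at 1 atm, K2CO3, toluene, 100 °C) should then close the lactone to 11.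

Step 7. The lactone may close again during or after the carboxylate alkylation (the C2' hydroxyl attacking the new ester), and residual hydroxide may cause O-benzylation of the alcohols. The fallback sets out from 11, removes the acyl electrophile by a detour in oxidation level, and comes back at 15.
- LiAlH4 in THF should reduce the lactone and the acetate to (2R,12R)-1-[3,5-bis(benzyloxy)-2-(hydroxymethyl)phenyl]tridecane-2,12-diol F5.
- TBSCl and imidazole in DMF at 0 °C should silylate only the primary benzylic alcohol, giving (2R,12R)-1-[3,5-bis(benzyloxy)-2-({[tert-butyl(dimethyl)silyl]oxy}methyl)phenyl]tridecane-2,12-diol F6.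
- Ac2O with DMAP should give (2R,12R)-1-[3,5-bis(benzyloxy)-2-({[tert-butyl(dimethyl)silyl]oxy}methyl)phenyl]tridecane-2,12-diyl diacetate F7.
- Bu4NF buffered with AcOH in THF should free (2R,12R)-1-[3,5-bis(benzyloxy)-2-(hydroxymethyl)phenyl]tridecane-2,12-diyl diacetate F8.
- PhI(OAc)2 with catalytic TEMPO in MeCN/H2O should oxidise it through (2R,12R)-1-[3,5-bis(benzyloxy)-2-formylphenyl]tridecane-2,12-diyl diacetate F9 to 2,4-bis(benzyloxy)-6-[(2R,12R)-2,12-bis(acetyloxy)tridecyl]benzoic acid F10.
- Hydrogenolysis (H2, 10% Pd/C, EtOAc) should then give 15.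

Step 5. The two oxirane epimers may be discriminated incompletely; they cannot be separated otherwise because the second stereocentre is remote, and half of the material is lost in any case. The fallback sets out from 5, takes both centres from the chiral pool, and comes back at 10.
- 1-Bromo-7-chloroheptane and Mg (insertion at C–Br only) should give 7-chloroheptylmagnesium bromide F11.
- F11 should open 5 under CuI catalysis to (2R)-10-chlorodecan-2-ol F12.
- Deprotonation with i-PrMgCl followed by Mg in refluxing THF should give the alkoxide-masked Grignard reagent chloromagnesium (2R)-10-(chloromagnesio)decan-2-olate F13.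
- F13 should open (R)-epichlorohydrin at its oxirane CH2 (CuI, −30 °C) to (2R,12R)-1-chlorotridecane-2,12-diol F14.
- K2CO3 in MeOH should close the oxirane without touching the stereocentre, giving (2R)-11-[(2R)-oxiran-2-yl]undecan-2-ol F15.
- Ac2O in pyridine should then give 10.

**Further compounds**

F1 | step 6 | 1,3-bis(benzyloxy)-5-bromobenzene | Brc1cc(OCc2ccccc2)cc(OCc2ccccc2)c1
F2 | step 6 | 3,5-bis(benzyloxy)phenylmagnesium bromide | Br[Mg]c1cc(OCc2ccccc2)cc(OCc2ccccc2)c1
F3 | step 6 | (2R,12R)-13-[3,5-bis(benzyloxy)phenyl]-12-hydroxytridecan-2-yl acetate | C[C@@H](OC(C)=O)CCCCCCCCC[C@@H](O)Cc1cc(OCc2ccccc2)cc(OCc2ccccc2)c1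
F4 | step 6 | (2R,12R)-13-[3,5-bis(benzyloxy)-2-bromophenyl]-12-hydroxytridecan-2-yl acetate | C[C@@H](OC(C)=O)CCCCCCCCC[C@@H](O)Cc1cc(OCc2ccccc2)cc(OCc2ccccc2)c1Br
F5 | step 7 | (2R,12R)-1-[3,5-bis(benzyloxy)-2-(hydroxymethyl)phenyl]tridecane-2,12-diol | C[C@@H](O)CCCCCCCCC[C@@H](O)Cc1cc(OCc2ccccc2)cc(OCc2ccccc2)c1CO
F6 | step 7 | (2R,12R)-1-[3,5-bis(benzyloxy)-2-({[tert-butyl(dimethyl)silyl]oxy}methyl)phenyl]tridecane-2,12-diol | C[C@@H](O)CCCCCCCCC[C@@H](O)Cc1cc(OCc2ccccc2)cc(OCc2ccccc2)c1CO[Si](C)(C)C(C)(C)C
F7 | step 7 | (2R,12R)-1-[3,5-bis(benzyloxy)-2-({[tert-butyl(dimethyl)silyl]oxy}methyl)phenyl]tridecane-2,12-diyl diacetate | C[C@@H](OC(C)=O)CCCCCCCCC[C@@H](OC(C)=O)Cc1cc(OCc2ccccc2)cc(OCc2ccccc2)c1CO[Si](C)(C)C(C)(C)C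
F8 | step 7 | (2R,12R)-1-[3,5-bis(benzyloxy)-2-(hydroxymethyl)phenyl]tridecane-2,12-diyl diacetate | C[C@@H](OC(C)=O)CCCCCCCCC[C@@H](OC(C)=O)Cc1cc(OCc2ccccc2)cc(OCc2ccccc2)c1CO
F9 | step 7 | (2R,12R)-1-[3,5-bis(benzyloxy)-2-formylphenyl]tridecane-2,12-diyl diacetate | C[C@@H](OC(C)=O)CCCCCCCCC[C@@H](OC(C)=O)Cc1cc(OCc2ccccc2)cc(OCc2ccccc2)c1C=O
F10 | step 7 | 2,4-bis(benzyloxy)-6-[(2R,12R)-2,12-bis(acetyloxy)tridecyl]benzoic acid | C[C@@H](OC(C)=O)CCCCCCCCC[C@@H](OC(C)=O)Cc1cc(OCc2ccccc2)cc(OCc2ccccc2)c1C(=O)O
F11 | step 5 | 7-chloroheptylmagnesium bromide | ClCCCCCCC[Mg]Br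
F12 | step 5 | (2R)-10-chlorodecan-2-ol | C[C@@H](O)CCCCCCCCCl
F13 | step 5 | chloromagnesium (2R)-10-(chloromagnesio)decan-2-olate | C[C@@H](O[Mg]Cl)CCCCCCCC[Mg]Cl
F14 | step 5 | (2R,12R)-1-chlorotridecane-2,12-diol | C[C@@H](O)CCCCCCCCC[C@@H](O)CCl
F15 | step 5 | (2R)-11-[(2R)-oxiran-2-yl]undecan-2-ol | C[C@@H](O)CCCCCCCCC[C@@H]1CO1
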